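**Retrosynthetic overview** (daucane numbering: five-membered ring C1–C2–C3–C4–C5, seven-membered ring C1–C5–C6–C7–C8–C9–C10)
- Feature: in the seven-membered ring the cis C9=C10 alkene sits between the methyl-bearing quaternary carbons C1 and C8(OH). The unit C8(Me)(O)–CH=CH–C1(Me) is 2,5-dimethylfuran with its ring oxygen as O8, and C5–C6(O)–C7 is a three-carbon oxyallyl unit.
- Late disconnections: the vanillate ester at O6, the C6 carbinol (hydroxyl-directed reduction of the C6 ketone), C4–C5 (intramolecular aldol) and C1–C2 (conjugate addition of a C2–C4 ketone-ketal chain).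
- Early disconnections: the C1–O bond of an oxygen bridge (enantiotopic β-elimination of a meso ketone), then C1–C5 and C7–C8 together by a (4+3) cycloaddition.
- Ring order: the seven-membered carbocycle first, as a meso 8-oxabicyclo[3.2.1]octenone; the five-membered ring last but four, by aldol.

Key step: step 1

Assumption: lithium (S,S)-bis(1-phenylethyl)amide is taken to remove the C2 proton of ketone 4 (the CH2 next to the R bridgehead); should the sense be the opposite, the (R,R)-amide is used and nothing else changes.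

**Step 1**
Reactants: 1 2,5-dimethylfuran; 2 1,1,3,3-tetrabromopropan-2-one
Product: 4 (1R,5S)-1,5-dimethyl-8-oxabicyclo[3.2.1]oct-6-en-3-one (meso), via dibromo cycloadduct 3 (not isolated)
Conditions: Zn(Cu), B(OEt)3, THF, 0 °C to rt; then Zn(Cu), NH4Cl, MeOH, rt
Reagents that add atoms: none
Why: Zinc removes two bromines from 2 to give a zinc-bound 1,3-dibromo-2-oxyallyl cation, a three-carbon two-π-electron unit that adds across C2 and C5 of the furan diene in a (4+3) cycloaddition (concerted, or attack at one α-carbon and collapse of the resulting cation onto the enolate), the closest known reaction type being the oxyallyl cation–furan cycloaddition that gives 8-oxabicyclo[3.2.1]oct-6-en-3-ones. The seven-membered carbocycle closes in cycloaddition mode, both new C–C bonds (the later C1–C5 and C7–C8) going to the methyl-bearing furan carbons, and the furan oxygen stays as a one-atom bridge. The two bridgehead stereocentres are cis by the geometry of the bridge, so the adduct is meso whatever the orientation of the bromines, which further Zn(Cu) with NH4Cl then removes. The selectivity needed is cycloaddition over electrophilic substitution of the furan, and the two α-methyl groups secure it because the first-formed cation has no α-hydrogen to lose and can only close. The furan is symmetric, so there is no regiochemical question, and no absolute configuration is set here; that is decided in step 2, when one of the two enantiotopic bridgehead C–O bonds is broken.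

**Step 2**
Reactants: 4 (1R,5S)-1,5-dimethyl-8-oxabicyclo[3.2.1]oct-6-en-3-one
Product: 7 (6S)-6-hydroxy-3,6-dimethylcyclohepta-2,4-dien-1-one, via lithium enolate 5 (not isolated), via lithium alkoxide 6 (not isolated)
Conditions: (S,S)-bis(1-phenylethyl)amine·HCl, n-BuLi (2 equiv), THF, −78 °C; then 4, −78 to 0 °C; aq NH4Cl
Reagents that add atoms: none
Why: Enantiotopic deprotonation of meso 8-oxabicyclo[3.2.1]oct-6-en-3-ones by a chiral lithium amide with LiCl is known, and on warming the enolate expels the bridging oxygen from the neighbouring bridgehead by E1cB β-elimination (strain relief and formation of the conjugated dienone, the resulting alkoxide being too poor a leaving group for a second elimination), so the choice of proton decides which bridgehead keeps its oxygen and fixes the S carbinol carbon that becomes C8.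

**Step 3**
Reactants: 7 (6S)-6-hydroxy-3,6-dimethylcyclohepta-2,4-dien-1-one
Product: 8 (6S)-3,6-dimethyl-6-[(triethylsilyl)oxy]cyclohepta-2,4-dien-1-one
Conditions: TESOTf, 2,6-lutidine, CH2Cl2, −78 °C
Reagents that add atoms: triethylsilyl trifluoromethanesulfonate (TESOTf), CC[Si](CC)(CC)OS(=O)(=O)C(F)(F)F
Why: Silyl triflate with 2,6-lutidine silylates hindered tertiary alcohols at low temperature faster than it enolises the ketone, and the ether blocks retro-aldol cleavage, removes the acidic proton before the Grignard step and turns the C8 oxygen into a bulky, non-coordinating group for facial control.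

**Step 4**
Reactants: 9 4-methylpent-1-en-3-one
Product: 11 2-(2-bromoethyl)-5,5-dimethyl-2-(propan-2-yl)-1,3-dioxane, via bromo ketone 10 (not isolated)
Conditions: HBr, CH2Cl2, 0 °C; then 2,2-dimethylpropane-1,3-diol, HC(OEt)3, TsOH (cat.), rt
Reagents that add atoms: hydrogen bromide, Br; 2,2-dimethylpropane-1,3-diol, OCC(C)(C)CO
Why: Conjugate addition of HBr to the vinyl ketone followed by acid-catalysed ketalisation with an orthoformate as water scavenger is the standard preparation of β-bromo ketone ketals, and the 5,5-dimethyl-1,3-dioxane is chosen because its Grignard reagent resists 1,3-elimination to a cyclopropane.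

**Step 5**
Reactants: 8 (6S)-3,6-dimethyl-6-[(triethylsilyl)oxy]cyclohepta-2,4-dien-1-one; 11 2-(2-bromoethyl)-5,5-dimethyl-2-(propan-2-yl)-1,3-dioxane
Product: 14 (3S,6S)-3-[2-(5,5-dimethyl-2-(propan-2-yl)-1,3-dioxan-2-yl)ethyl]-3,6-dimethyl-6-[(triethylsilyl)oxy]cyclohept-4-en-1-one, via Grignard reagent 12 (not isolated), via silyl enol ether 13 (not isolated)
Conditions: 11, Mg, THF, rt; then added slowly to 8, CuBr·SMe2 (cat.), TMSCl, HMPA, THF, −78 °C; then aq citric acid, 0 °C
Reagents that add atoms: none
Why: Copper-catalysed conjugate addition of a Grignard reagent accelerated by TMSCl and HMPA should deliver the chain to the methyl-bearing β-carbon C1, since silylative trapping at the β-cuprate stage favours 1,4- over 1,6-addition and the δ-carbon C9 is neopentyl, and the new quaternary centre is set by attack on the face opposite the pseudoaxial triethylsilyloxy group at C8, which places the chain trans to that oxygen.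

**Step 6**
Reactants: 14 (3S,6S)-3-[2-(5,5-dimethyl-2-(propan-2-yl)-1,3-dioxan-2-yl)ethyl]-3,6-dimethyl-6-[(triethylsilyl)oxy]cyclohept-4-en-1-one
Product: 15 (3S,6S)-3,6-dimethyl-3-(4-methyl-3-oxopentyl)-6-[(triethylsilyl)oxy]cyclohept-4-en-1-one
Conditions: PPTS, acetone–H2O, 50 °C
Reagents that add atoms: water, O
Why: Mild acid-catalysed ketal hydrolysis frees the isopropyl ketone, while the hindered tertiary triethylsilyl ether and the ring alkene should be untouched at this acidity.

**Step 7**
Reactants: 15 (3S,6S)-3,6-dimethyl-3-(4-methyl-3-oxopentyl)-6-[(triethylsilyl)oxy]cyclohept-4-en-1-one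
Product: 16 (3R,3aR,6S,8aR)-3-hydroxy-6,8a-dimethyl-3-(propan-2-yl)-6-[(triethylsilyl)oxy]-2,3,3a,5,6,8a-hexahydroazulen-4(1H)-one
Conditions: KOH (cat.), MeOH, 0 °C to rt; other ketols and recovered 15 resubmitted
Reagents that add atoms: none
Why: Base-mediated intramolecular aldol addition of the 1,6-diketone (a cyclopentannulation stopped at the ketol) closes the five-membered ring by attack of the C5 enolate on the isopropyl ketone, the alternative closure from C3 onto C6 giving only a strained bridged ketol that reverts, and under these reversible conditions C4 and C5 are expected to settle in the ketol with the hydroxyl hydrogen-bonded syn to the C6 carbonyl, the isopropyl group anti to C6 and trans to the angular methyl, and the trans ring fusion, whose angular methyl has no syn-axial partner because C6 and C9 are sp2, while low temperature and catalytic hydroxide avoid dehydration and β-elimination of the silyloxy group.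

**Step 8**
Reactants: 16 (3R,3aR,6S,8aR)-3-hydroxy-6,8a-dimethyl-3-(propan-2-yl)-6-[(triethylsilyl)oxy]-2,3,3a,5,6,8a-hexahydroazulen-4(1H)-one
Product: 17 (3R,3aS,4S,6S,8aR)-6,8a-dimethyl-3-(propan-2-yl)-6-[(triethylsilyl)oxy]-1,2,3,3a,4,5,6,8a-octahydroazulene-3,4-diol
Conditions: Me4NBH(OAc)3, MeCN–AcOH, −30 to −20 °C
Reagents that add atoms: none
Why: In this Evans–Saksena directed reduction the C4 hydroxyl exchanges onto boron and delivers hydride through a six-membered transition state to the face of the C6 carbonyl on which it lies, giving the 1,3-anti diol with the new C6 hydroxyl on the face opposite the C4 hydroxyl.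

**Step 9**
Reactants: 18 4-hydroxy-3-methoxybenzoic acid (vanillic acid)
Product: 20 4-[(tert-butyldimethylsilyl)oxy]-3-methoxybenzoic acid, via bis-silylated vanillate 19 (not isolated)
Conditions: TBSCl, imidazole, DMF, rt; then AcOH, THF–H2O, rt
Reagents that add atoms: tert-butyldimethylsilyl chloride (TBSCl), CC(C)(C)[Si](C)(C)Cl
Why: Silylation of both phenol and acid followed by selective hydrolysis of the labile silyl ester is the standard way to mask only the phenol of a hydroxybenzoic acid, which prevents self-acylation in the coupling.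

**Step 10**
Reactants: 17 (3R,3aS,4S,6S,8aR)-6,8a-dimethyl-3-(propan-2-yl)-6-[(triethylsilyl)oxy]-1,2,3,3a,4,5,6,8a-octahydroazulene-3,4-diol; 20 4-[(tert-butyldimethylsilyl)oxy]-3-methoxybenzoic acid
Product: 21 (3R,3aS,4S,6S,8aR)-3-hydroxy-6,8a-dimethyl-3-(propan-2-yl)-6-[(triethylsilyl)oxy]-1,2,3,3a,4,5,6,8a-octahydroazulen-4-yl 4-[(tert-butyldimethylsilyl)oxy]-3-methoxybenzoate
Conditions: DCC, DMAP, CH2Cl2, rt
Reagents that add atoms: none
Why: Steglich esterification (carbodiimide activation with DMAP acyl transfer) acylates the only secondary hydroxyl with retention at C6, the tertiary C4 hydroxyl being inert under these conditions and the C8 oxygen and the phenol being silylated.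

**Step 11**
Reactants: 21 (3R,3aS,4S,6S,8aR)-3-hydroxy-6,8a-dimethyl-3-(propan-2-yl)-6-[(triethylsilyl)oxy]-1,2,3,3a,4,5,6,8a-octahydroazulen-4-yl 4-[(tert-butyldimethylsilyl)oxy]-3-methoxybenzoate
Product: 22 (3R,3aS,4S,6S,8aR)-3,6-dihydroxy-6,8a-dimethyl-3-(propan-2-yl)-1,2,3,3a,4,5,6,8a-octahydroazulen-4-yl 4-hydroxy-3-methoxybenzoate (CNP0243386.2)
Conditions: TBAF, AcOH, THF, 0 °C to rt
Reagents that add atoms: none
Why: Fluoride cleaves the aryl tert-butyldimethylsilyl ether and the tertiary triethylsilyl ether in one operation, and the acetic acid buffer keeps the phenoxide from attacking the ester and spares the tertiary allylic alcohol from ionisation.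

**Compound list**
1 | 2,5-dimethylfuran | Cc1ccc(C)o1 | starting material
2 | 1,1,3,3-tetrabromopropan-2-one | O=C(C(Br)Br)C(Br)Br | starting material
3 | 2,4-dibromo-1,5-dimethyl-8-oxabicyclo[3.2.1]oct-6-en-3-one (bromide epimers, bridgeheads cis) | O=C1C(Br)[C@@]2(C)C=C[C@@](C)(C1Br)O2 | intermediate
4 | (1R,5S)-1,5-dimethyl-8-oxabicyclo[3.2.1]oct-6-en-3-one (meso) | O=C1C[C@@]2(C)C=C[C@@](C)(C1)O2 | intermediate
5 | lithium (1S,5S)-1,5-dimethyl-8-oxabicyclo[3.2.1]octa-2,6-dien-3-olate | [Li+].[O-]C1=C[C@]2(C)C=C[C@](C)(C1)O2 | intermediate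
6 | lithium (1S)-1,4-dimethyl-6-oxocyclohepta-2,4-dien-1-olate | [Li+].[O-][C@]1(C)C=CC(C)=CC(=O)C1 | intermediate
7 | (6S)-6-hydroxy-3,6-dimethylcyclohepta-2,4-dien-1-one | O=C1C[C@](C)(O)C=CC(C)=C1 | intermediate
8 | (6S)-3,6-dimethyl-6-[(triethylsilyl)oxy]cyclohepta-2,4-dien-1-one | O=C1C[C@](C)(O[Si](CC)(CC)CC)C=CC(C)=C1 | intermediate
9 | 4-methylpent-1-en-3-one | CC(C)C(=O)C=C | starting material
10 | 1-bromo-4-methylpentan-3-one | CC(C)C(=O)CCBr | intermediate
11 | 2-(2-bromoethyl)-5,5-dimethyl-2-(propan-2-yl)-1,3-dioxane | CC(C)C1(CCBr)OCC(C)(C)CO1 | intermediate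
12 | [2-(5,5-dimethyl-2-(propan-2-yl)-1,3-dioxan-2-yl)ethyl]magnesium bromide | CC(C)C1(CC[Mg]Br)OCC(C)(C)CO1 | intermediate
13 | trimethylsilyl enol ether of 14 (C5=C6, O6–SiMe3; 3R,6S as a cyclohepta-1,4-diene) | C[Si](C)(C)OC1=C[C@](C)(CCC2(C(C)C)OCC(C)(C)CO2)C=C[C@@](C)(O[Si](CC)(CC)CC)C1 | intermediate
14 | (3S,6S)-3-[2-(5,5-dimethyl-2-(propan-2-yl)-1,3-dioxan-2-yl)ethyl]-3,6-dimethyl-6-[(triethylsilyl)oxy]cyclohept-4-en-1-one | O=C1C[C@](C)(O[Si](CC)(CC)CC)C=C[C@@](C)(CCC2(C(C)C)OCC(C)(C)CO2)C1 | intermediate
15 | (3S,6S)-3,6-dimethyl-3-(4-methyl-3-oxopentyl)-6-[(triethylsilyl)oxy]cyclohept-4-en-1-one | O=C1C[C@](C)(O[Si](CC)(CC)CC)C=C[C@@](C)(CCC(=O)C(C)C)C1 | intermediate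
16 | (3R,3aR,6S,8aR)-3-hydroxy-6,8a-dimethyl-3-(propan-2-yl)-6-[(triethylsilyl)oxy]-2,3,3a,5,6,8a-hexahydroazulen-4(1H)-one | O=C1C[C@](C)(O[Si](CC)(CC)CC)C=C[C@@]2(C)CC[C@@](O)(C(C)C)[C@H]12 | intermediate
17 | (3R,3aS,4S,6S,8aR)-6,8a-dimethyl-3-(propan-2-yl)-6-[(triethylsilyl)oxy]-1,2,3,3a,4,5,6,8a-octahydroazulene-3,4-diol | O[C@H]1C[C@](C)(O[Si](CC)(CC)CC)C=C[C@@]2(C)CC[C@@](O)(C(C)C)[C@H]12 | intermediate
18 | 4-hydroxy-3-methoxybenzoic acid (vanillic acid) | COc1cc(C(=O)O)ccc1O | starting material
19 | tert-butyldimethylsilyl 4-[(tert-butyldimethylsilyl)oxy]-3-methoxybenzoate | COc1cc(C(=O)O[Si](C)(C)C(C)(C)C)ccc1O[Si](C)(C)C(C)(C)C | intermediate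
20 | 4-[(tert-butyldimethylsilyl)oxy]-3-methoxybenzoic acid | COc1cc(C(=O)O)ccc1O[Si](C)(C)C(C)(C)C | intermediate
21 | (3R,3aS,4S,6S,8aR)-3-hydroxy-6,8a-dimethyl-3-(propan-2-yl)-6-[(triethylsilyl)oxy]-1,2,3,3a,4,5,6,8a-octahydroazulen-4-yl 4-[(tert-butyldimethylsilyl)oxy]-3-methoxybenzoate | COc1cc(C(=O)O[C@H]2C[C@](C)(O[Si](CC)(CC)CC)C=C[C@@]3(C)CC[C@@](O)(C(C)C)[C@H]23)ccc1O[Si](C)(C)C(C)(C)C | intermediate
22 | (3R,3aS,4S,6S,8aR)-3,6-dihydroxy-6,8a-dimethyl-3-(propan-2-yl)-1,2,3,3a,4,5,6,8a-octahydroazulen-4-yl 4-hydroxy-3-methoxybenzoate | COc1cc(C(=O)O[C@H]2C[C@](C)(O)C=C[C@@]3(C)CC[C@@](O)(C(C)C)[C@H]23)ccc1O | target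

**Step count**
Total: 11 steps (steps 4 and 9 prepare the two side reagents). Longest linear sequence: 9 steps (1, 2, 3, 5, 6, 7, 8, 10, 11).

**Steps most likely to fail**

Step 7 carries the most risk. The reversible aldol may close through the side-chain enolate onto C6, may equilibrate towards the cis-fused ketol rather than the trans-fused one, or may drain irreversibly by dehydration or by β-elimination of silanol from C8.

Step 5 is next. The chain may add 1,6 at C9 instead of 1,4 at C1, the remote C8 group may give poor facial selectivity, and the basic Grignard reagent may enolise the ketone and expel silanol to a tropone. The fallback delivers the carbon to C1 by a sigmatropic shift and sets out from 8: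
- Allylmagnesium bromide adds 1,2 to the ketone, anti to the C8 silyloxy group, to give the allyl carbinol F1.
- KH with 18-crown-6 in THF triggers an anionic oxy-Cope rearrangement that carries the allyl group suprafacially to C1 and gives the allyl ketone F2.
- Dicyclohexylborane, then NaBO3, converts the terminal alkene into the primary alcohol F3.
- Dess–Martin periodinane gives the keto aldehyde F4.
- i-PrMgCl at −78 °C adds to the aldehyde only and gives the isopropyl carbinol F5.
- A second Dess–Martin oxidation gives diketone 15, where the route is rejoined.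

Step 2 is third. The enolate may open slowly or incompletely, enantiomeric purity may erode by proton exchange during warming in the presence of the amine, and excess base may deprotonate the dienone further. The fallback separates the asymmetric deprotonation from the ring opening and sets out from 4. The same lithium amide is used at −100 °C with TMSCl present from the start (in situ quench), which gives the trimethylsilyl enol ether F6; this is isolated free of amine. MeLi in THF then regenerates lithium enolate 5, which opens on warming and gives 7 after work-up, where the route is rejoined.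

**Further compounds**
F1 | step 5 | (1R,6S)-3,6-dimethyl-1-(prop-2-en-1-yl)-6-[(triethylsilyl)oxy]cyclohepta-2,4-dien-1-ol | C=CC[C@@]1(O)C[C@](C)(O[Si](CC)(CC)CC)C=CC(C)=C1
F2 | step 5 | (3S,6S)-3,6-dimethyl-3-(prop-2-en-1-yl)-6-[(triethylsilyl)oxy]cyclohept-4-en-1-one | O=C1C[C@](C)(O[Si](CC)(CC)CC)C=C[C@@](C)(CC=C)C1
F3 | step 5 | (3S,6S)-3-(3-hydroxypropyl)-3,6-dimethyl-6-[(triethylsilyl)oxy]cyclohept-4-en-1-one | O=C1C[C@](C)(O[Si](CC)(CC)CC)C=C[C@@](C)(CCCO)C1
F4 | step 5 | 3-[(1S,4S)-1,4-dimethyl-6-oxo-4-[(triethylsilyl)oxy]cyclohept-2-en-1-yl]propanal | O=C1C[C@](C)(O[Si](CC)(CC)CC)C=C[C@@](C)(CCC=O)C1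
F5 | step 5 | (3S,6S)-3-(3-hydroxy-4-methylpentyl)-3,6-dimethyl-6-[(triethylsilyl)oxy]cyclohept-4-en-1-one (carbinol epimers) | O=C1C[C@](C)(O[Si](CC)(CC)CC)C=C[C@@](C)(CCC(O)C(C)C)C1
F6 | step 2 | trimethyl{[(1S,5S)-1,5-dimethyl-8-oxabicyclo[3.2.1]octa-2,6-dien-3-yl]oxy}silane | C[Si](C)(C)OC1=C[C@]2(C)C=C[C@](C)(C1)O2
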